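## Retrosynthetic overview

1. Target ⇒ bridgehead (C1) benzoylation of the debenzoyl tetracycle, which comes from a radical cascade (C3–Ca, then Cb–Cc) on a 3-bromo-7-endo-prenyl bicyclo[3.3.1]nonane-2,4,9-trione.
2. Bicyclic trione ⇒ a 2-acyl-2-geranylcyclohexanone carrying an α-oxo ketene dithioacetal; ring A closes by intramolecular enolate addition–elimination (C1–C2 bond).
3. Quaternary C5 ⇒ anti-selective geranylation of a 2-acylcyclohexanone; the acyl arm (C4, C3 and the C3 prenyl group) ⇒ intermolecular aldol of (S)-3,3-dimethyl-4-prenylcyclohexanone with 5-methylhex-4-enal.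
4. The cyclohexanone (ring B, C7 stereocentre) ⇒ key enantioselective intermolecular Michael addition of 5-methylhex-4-enal to methyl vinyl ketone, then aldol condensation and two methyl conjugate additions.
5. Ring order: ring B (cyclohexanone) → ring A (bicyclo[3.3.1] core) → seven-membered ring → cyclopentane (the last two in one cascade).

Assumption: core locants follow bicyclo[3.3.1]nonane-2,4,9-trione numbering (C1 benzoyl bridgehead, C3 between the C2 and C4 ketones, C5 geranyl bridgehead, C7 ring CH, C8 gem-dimethyl carbon, C9 bridging ketone); Ca–Cd are the cyclopentane carbons (Ca = CH bonded to C3, Cb = CMe2, Cc = CH–iPr, Cd = CH2); prenyl = 3-methylbut-2-en-1-yl, geranyl = (2E)-3,7-dimethylocta-2,6-dien-1-yl.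

## Route

Step 1
Reactants: 1 2-methylbut-3-en-2-ol; 2 ethyl vinyl ether
Product: 4 5-methylhex-4-enal, via allyl vinyl ether 3 (not isolated)
Conditions: 2 (3 equiv), H3PO4 (1 mol %), sealed vessel, 150 °C
Reagents that add atoms: none
Why: Acid-catalysed transetherification gives the tertiary allyl vinyl ether, which undergoes a Claisen rearrangement (Saucy–Marbet variant) to the γ,δ-unsaturated aldehyde; no stereocentre is formed.

Step 2
Reactants: 4 5-methylhex-4-enal; 5 methyl vinyl ketone
Product: 6 (2S)-2-(3-methylbut-2-en-1-yl)-5-oxohexanal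
Conditions: (S)-2-[methoxy(diphenyl)methyl]pyrrolidine (5 mol %), ethyl 3,4-dihydroxybenzoate (20 mol %), 5 (1.5 equiv), neat, 4 °C
Reagents that add atoms: none
Why: Key intermolecular Michael addition under enamine catalysis: the (E)-enamine of 4 is attacked by the enone on the face away from the CPh2OMe group, which sets the (S) centre (future C7) from which every other stereocentre is relayed.

Step 3
Reactants: 6 (2S)-2-(3-methylbut-2-en-1-yl)-5-oxohexanal
Product: 7 (4S)-4-(3-methylbut-2-en-1-yl)cyclohex-2-en-1-one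
Conditions: LiOH·H2O (0.1 equiv), iPrOH, 0 °C to rt
Reagents that add atoms: none
Why: Intramolecular aldol condensation (methyl ketone enolate onto the aldehyde, then E1cB loss of water) closes ring B faster than the aldehyde α-centre epimerises, so the stereocentre is carried over as C4 of the enone.

Step 4
Reactants: 7 (4S)-4-(3-methylbut-2-en-1-yl)cyclohex-2-en-1-one
Product: 8 trimethyl{[(3S,4S)-3-methyl-4-(3-methylbut-2-en-1-yl)cyclohex-1-en-1-yl]oxy}silane
Conditions: MeMgBr (1.3 equiv), CuBr·SMe2 (5 mol %), Me3SiCl (2 equiv), THF, −78 °C; Et3N, non-aqueous work-up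
Reagents that add atoms: methylmagnesium bromide, C[Mg]Br; chlorotrimethylsilane, C[Si](C)(C)Cl
Why: Copper-catalysed conjugate addition with silyl trapping of the enolate delivers methyl anti to the C4 prenyl group (3,4-trans), a centre that is erased again in step 5.

Step 5
Reactants: 8 trimethyl{[(3S,4S)-3-methyl-4-(3-methylbut-2-en-1-yl)cyclohex-1-en-1-yl]oxy}silane
Product: 9 (4S)-3-methyl-4-(3-methylbut-2-en-1-yl)cyclohex-2-en-1-one
Conditions: Pd(OAc)2 (1.05 equiv), MeCN, rt
Reagents that add atoms: none
Why: Saegusa–Ito oxidation: the divalent palladium enolate formed from the silyl enol ether undergoes β-hydride elimination to give the enone regiospecifically, leaving the remote trisubstituted alkene and the C4 centre untouched.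

Step 6
Reactants: 9 (4S)-3-methyl-4-(3-methylbut-2-en-1-yl)cyclohex-2-en-1-one
Product: 10 (4S)-3,3-dimethyl-4-(3-methylbut-2-en-1-yl)cyclohexan-1-one
Conditions: MeMgBr (1.5 equiv), CuBr·SMe2 (10 mol %), THF, −40 to 0 °C; then H2O
Reagents that add atoms: methylmagnesium bromide, C[Mg]Br
Why: A second copper-catalysed conjugate addition to the β-methyl enone builds the gem-dimethyl carbon (future C8), which is not stereogenic, and the adjacent centre is not enolisable.

Step 7
Reactants: 10 (4S)-3,3-dimethyl-4-(3-methylbut-2-en-1-yl)cyclohexan-1-one; 4 5-methylhex-4-enal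
Product: 12 (4R)-2-(1-hydroxy-5-methylhex-4-en-1-yl)-5,5-dimethyl-4-(3-methylbut-2-en-1-yl)cyclohexan-1-one, via lithium enolate 11 (not isolated)
Conditions: LiN(iPr)2 (1.05 equiv), THF, −78 °C; then 4 (1.1 equiv), −78 °C; then H2O
Reagents that add atoms: none
Why: Kinetic deprotonation takes the α-methylene remote from the neopentylic side and the lithium enolate adds to the aldehyde in an intermolecular aldol reaction that joins ring B to the C4–C3–prenyl arm; the two new centres are removed in steps 8 and 9.

Step 8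
Reactants: 12 (4R)-2-(1-hydroxy-5-methylhex-4-en-1-yl)-5,5-dimethyl-4-(3-methylbut-2-en-1-yl)cyclohexan-1-one
Product: 13 (4R)-5,5-dimethyl-4-(3-methylbut-2-en-1-yl)-2-(5-methylhex-4-enoyl)cyclohexan-1-one
Conditions: Dess–Martin periodinane (1.2 equiv), CH2Cl2, 0 °C to rt
Reagents that add atoms: none
Why: Dess–Martin oxidation of the β-hydroxy ketone gives the enolised 1,3-diketone without touching the alkenes; C2 becomes epimerisable and C4 is unaffected.

Step 9
Reactants: 13 (4R)-5,5-dimethyl-4-(3-methylbut-2-en-1-yl)-2-(5-methylhex-4-enoyl)cyclohexan-1-one; 14 geranyl bromide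
Product: 15 (2R,4R)-2-geranyl-5,5-dimethyl-4-(3-methylbut-2-en-1-yl)-2-(5-methylhex-4-enoyl)cyclohexan-1-one
Conditions: K2CO3 (2 equiv), 14 (1.2 equiv), acetone, 50 °C
Reagents that add atoms: none
Why: C-Alkylation (SN2) of the diketone enolate: the allylic bromide adds axially to C2 on the face opposite the C4 prenyl group (the other face needs a twist-boat blocked by the axial C5 methyl), so the acyl group ends cis to the prenyl group, as the 7-endo series requires.

Step 10
Reactants: 15 (2R,4R)-2-geranyl-5,5-dimethyl-4-(3-methylbut-2-en-1-yl)-2-(5-methylhex-4-enoyl)cyclohexan-1-one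
Product: 17 (2S,4R)-2-{2-[bis(methylsulfanyl)methylidene]-5-methylhex-4-enoyl}-2-geranyl-5,5-dimethyl-4-(3-methylbut-2-en-1-yl)cyclohexan-1-one, via dilithium dithiolate 16 (not isolated)
Conditions: LiN(SiMe3)2 (1.1 equiv), THF, −78 °C; CS2 (1.2 equiv); LiN(SiMe3)2 (1.1 equiv), −78 to 0 °C; MeI (3 equiv), 0 °C to rt
Reagents that add atoms: carbon disulfide, S=C=S; iodomethane, CI
Why: α-Oxo ketene dithioacetal formation: the acyl α-methylene is deprotonated in preference to the neopentylic ring methylene, adds to CS2, is deprotonated again and S-methylated twice; no stereocentre is involved (the descriptor change at C2 is only a priority change).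

Step 11
Reactants: 17 (2S,4R)-2-{2-[bis(methylsulfanyl)methylidene]-5-methylhex-4-enoyl}-2-geranyl-5,5-dimethyl-4-(3-methylbut-2-en-1-yl)cyclohexan-1-one
Product: 18 5-geranyl-8,8-dimethyl-2-(methylsulfanyl)-3,7-bis(3-methylbut-2-en-1-yl)bicyclo[3.3.1]non-2-ene-4,9-dione (C7 prenyl endo)
Conditions: KN(SiMe3)2 (1.2 equiv), THF, −78 °C to rt; then H2O
Reagents that add atoms: none
Why: Intramolecular conjugate addition–elimination (a vinylogous Claisen-type acylation): the ring-ketone enolate, which can only form at C1, attacks the bis(methylsulfanyl) carbon and expels methanethiolate to close ring A, and because the acyl arm is cis to the prenyl group the bicyclo[3.3.1] core forms with that group endo and both bridgeheads fixed by the C5 centre.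

Step 12
Reactants: 18 5-geranyl-8,8-dimethyl-2-(methylsulfanyl)-3,7-bis(3-methylbut-2-en-1-yl)bicyclo[3.3.1]non-2-ene-4,9-dione
Product: 19 5-geranyl-2-hydroxy-8,8-dimethyl-3,7-bis(3-methylbut-2-en-1-yl)bicyclo[3.3.1]non-2-ene-4,9-dione (enol of the 2,4,9-trione)
Conditions: LiOH (5 equiv), 1,4-dioxane/H2O (3:1), 90 °C; then 1 M HCl
Reagents that add atoms: lithium hydroxide, [Li+].[OH-]
Why: Hydrolysis by addition–elimination of hydroxide at the vinylogous thioester carbon gives the vinylogous acid, whose anion shields the triketone from retro-Claisen cleavage; no stereocentre is touched.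

Step 13
Reactants: 19 5-geranyl-2-hydroxy-8,8-dimethyl-3,7-bis(3-methylbut-2-en-1-yl)bicyclo[3.3.1]non-2-ene-4,9-dione
Product: 20 3-bromo-5-geranyl-8,8-dimethyl-3,7-bis(3-methylbut-2-en-1-yl)bicyclo[3.3.1]nonane-2,4,9-trione
Conditions: N-bromosuccinimide (1.0 equiv), CH2Cl2, −78 to 0 °C, dark
Reagents that add atoms: N-bromosuccinimide, O=C1CCC(=O)N1Br
Why: Electrophilic α-bromination of the enolised β-diketone at C3 is far faster than any reaction of the isolated trisubstituted alkenes, and the C3 configuration is immaterial because it becomes a planar radical.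

Step 14
Reactants: 20 3-bromo-5-geranyl-8,8-dimethyl-3,7-bis(3-methylbut-2-en-1-yl)bicyclo[3.3.1]nonane-2,4,9-trione
Product: 21 debenzoyl tetracyclic triketone (target skeleton with H on bridgehead C1)
Conditions: (Me3Si)3SiH (1.3 equiv) and azobisisobutyronitrile (0.2 equiv) added over 6 h, toluene (5 mM), 90 °C
Reagents that add atoms: none
Why: Radical cyclisation cascade: bromine abstraction gives the C3 radical, which closes the seven-membered ring onto the inner carbon of the endo C7 prenyl group (the cage fixes C3, the alkene face sets Ca with CMe2 on the C1/C8 side), the tertiary radical then closes the cyclopentane by 5-exo-trig addition to the C3 prenyl group through a chair-like Beckwith–Houk transition state (isopropyl trans to the CH2 bridge at Cc), and the last tertiary radical takes hydrogen from the silane; the Ca epimer is removed by chromatography.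

Step 15
Reactants: 21 debenzoyl tetracyclic triketone; 22 benzoyl chloride
Product: 24 target CNP0155129.1, via bridgehead lithio ketone 23 (not isolated)
Conditions: lithium 2,2,6,6-tetramethylpiperidide (1.5 equiv), THF, −78 °C; then 22 (2 equiv), −78 to 0 °C; then H2O
Reagents that add atoms: none
Why: Bridgehead deprotonation–C-acylation: C1–H is the only hydrogen α to a carbonyl (between the C2 and C9 ketones), the bridgehead carbanion cannot O-acylate without forming an anti-Bredt enol ester, and benzoyl chloride therefore reacts at carbon with retention to give the target.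

## Compound list

1 | 2-methylbut-3-en-2-ol | CC(C)(O)C=C | starting material
2 | ethyl vinyl ether | C=COCC | starting material
3 | 3-methyl-3-(vinyloxy)but-1-ene (allyl vinyl ether, not isolated) | C=COC(C)(C)C=C | intermediate
4 | 5-methylhex-4-enal | CC(C)=CCCC=O | intermediate
5 | methyl vinyl ketone (but-3-en-2-one) | CC(=O)C=C | starting material
6 | (2S)-2-(3-methylbut-2-en-1-yl)-5-oxohexanal | CC(=O)CC[C@@H](CC=C(C)C)C=O | intermediate
7 | (4S)-4-(3-methylbut-2-en-1-yl)cyclohex-2-en-1-one | O=C1CC[C@@H](CC=C(C)C)C=C1 | intermediate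
8 | trimethyl{[(3S,4S)-3-methyl-4-(3-methylbut-2-en-1-yl)cyclohex-1-en-1-yl]oxy}silane (3,4-trans) | C[Si](C)(C)OC1=C[C@@H](C)[C@H](CC=C(C)C)CC1 | intermediate
9 | (4S)-3-methyl-4-(3-methylbut-2-en-1-yl)cyclohex-2-en-1-one | O=C1CC[C@@H](CC=C(C)C)C(C)=C1 | intermediate
10 | (4S)-3,3-dimethyl-4-(3-methylbut-2-en-1-yl)cyclohexan-1-one | O=C1CC[C@@H](CC=C(C)C)C(C)(C)C1 | intermediate
11 | lithium enolate of 10 (enolised away from the gem-dimethyl carbon; prenyl-bearing centre unchanged; not isolated) | [Li+].[O-]C1=CC[C@@H](CC=C(C)C)C(C)(C)C1 | intermediate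
12 | (4R)-2-(1-hydroxy-5-methylhex-4-en-1-yl)-5,5-dimethyl-4-(3-methylbut-2-en-1-yl)cyclohexan-1-one (mixture at C2 and the carbinol carbon) | O=C1C(C(O)CCC=C(C)C)C[C@@H](CC=C(C)C)C(C)(C)C1 | intermediate
13 | (4R)-5,5-dimethyl-4-(3-methylbut-2-en-1-yl)-2-(5-methylhex-4-enoyl)cyclohexan-1-one (keto/enol mixture) | O=C1C(C(=O)CCC=C(C)C)C[C@@H](CC=C(C)C)C(C)(C)C1 | intermediate
14 | geranyl bromide ((2E)-1-bromo-3,7-dimethylocta-2,6-diene) | CC(C)=CCC/C(C)=C/CBr | starting material
15 | (2R,4R)-2-geranyl-5,5-dimethyl-4-(3-methylbut-2-en-1-yl)-2-(5-methylhex-4-enoyl)cyclohexan-1-one (acyl cis to prenyl) | CC(C)=CCC/C(C)=C/C[C@]1(C(=O)CCC=C(C)C)C[C@@H](CC=C(C)C)C(C)(C)CC1=O | intermediate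
16 | dilithium ene-1,1-dithiolate of 15 (acyl arm C(=O)–C(prenyl)=C(SLi)2; not isolated) | [Li+].[Li+].CC(C)=CCC/C(C)=C/C[C@]1(C(=O)C(CC=C(C)C)=C([S-])[S-])C[C@@H](CC=C(C)C)C(C)(C)CC1=O | intermediate
17 | (2S,4R)-2-{2-[bis(methylsulfanyl)methylidene]-5-methylhex-4-enoyl}-2-geranyl-5,5-dimethyl-4-(3-methylbut-2-en-1-yl)cyclohexan-1-one (same spatial arrangement as 15) | CC(C)=CCC/C(C)=C/C[C@]1(C(=O)C(CC=C(C)C)=C(SC)SC)C[C@@H](CC=C(C)C)C(C)(C)CC1=O | intermediate
18 | 5-geranyl-8,8-dimethyl-2-(methylsulfanyl)-3,7-bis(3-methylbut-2-en-1-yl)bicyclo[3.3.1]non-2-ene-4,9-dione (C7 prenyl endo, on the face of the C2–C4 bridge; H on C1) | CC(C)=CCC/C(C)=C/C[C@@]12C[C@@H](CC=C(C)C)C(C)(C)[C@H](C2=O)C(SC)=C(CC=C(C)C)C1=O | intermediate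
19 | 5-geranyl-2-hydroxy-8,8-dimethyl-3,7-bis(3-methylbut-2-en-1-yl)bicyclo[3.3.1]non-2-ene-4,9-dione (enol of the 2,4,9-trione; C7 prenyl endo) | CC(C)=CCC/C(C)=C/C[C@@]12C[C@@H](CC=C(C)C)C(C)(C)[C@H](C2=O)C(O)=C(CC=C(C)C)C1=O | intermediate
20 | 3-bromo-5-geranyl-8,8-dimethyl-3,7-bis(3-methylbut-2-en-1-yl)bicyclo[3.3.1]nonane-2,4,9-trione (C7 prenyl endo; C3 epimer not defined) | CC(C)=CCC/C(C)=C/C[C@@]12C[C@@H](CC=C(C)C)C(C)(C)[C@H](C2=O)C(=O)C(Br)(CC=C(C)C)C1=O | intermediate
21 | debenzoyl tetracyclic triketone (target skeleton with H on bridgehead C1; other centres as in the target) | CC(C)=CCC/C(C)=C/C[C@@]12C[C@H]3C[C@@H]4C(C)(C)[C@@H](C(C)C)C[C@]4(C1=O)C(=O)[C@@H](C2=O)C3(C)C | intermediate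
22 | benzoyl chloride | O=C(Cl)c1ccccc1 | starting material
23 | C1-lithio derivative of 21 (bridgehead lithio ketone, not isolated) | CC(C)=CCC/C(C)=C/C[C@@]12C[C@H]3C[C@@H]4C(C)(C)[C@@H](C(C)C)C[C@]4(C1=O)C(=O)[C@@]([Li])(C2=O)C3(C)C | intermediate
24 | CNP0155129.1 (C1-benzoyl, C5-geranyl tetracyclic tetraketone) | CC(C)=CCC/C(C)=C/C[C@@]12C[C@H]3C[C@@H]4C(C)(C)[C@@H](C(C)C)C[C@]4(C1=O)C(=O)[C@@](C(=O)c1ccccc1)(C2=O)C3(C)C | target

## Step count and risks

Total step count: 15. Longest linear sequence: 15 steps (1 and 2 to 24; aldehyde 4 is used twice).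

Three steps most likely to fail:

Step 11 (closure of ring A). The enolate carbon is neopentylic and ring B must place the acyl arm and the C7 prenyl group on the same face, so cyclisation may be slow or divert to O-attack. The fallback sets out from 17: the ring ketone is silylated (Me3SiOTf, Et3N, CH2Cl2, 0 °C) to the trimethylsilyl enol ether F1, and the ring is then closed under Lewis-acid instead of base control by a Mukaiyama–Michael addition–elimination (BF3·OEt2 or catalytic Me3SiOTf, CH2Cl2, −78 °C). This comes back to the route at 18.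

Step 14 (radical cascade). Premature hydrogen transfer to the first or second radical and the facial selectivity at Ca are the uncertainties; I cannot predict the Ca epimer ratio with confidence. The fallback sets out from enol 19 (20 is skipped) and runs the cascade oxidatively with Mn(OAc)3·2H2O and Cu(OAc)2 in AcOH at rt. Trivalent manganese generates the same C3 radical with no hydrogen donor present, and divalent copper oxidises the final tertiary radical to the isopropenyl tetracycle F2. RhCl(PPh3)3 under H2 (benzene, rt) then reduces only the 1,1-disubstituted alkene and leaves the trisubstituted geranyl alkenes alone, which comes back to the route at 21.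

Step 15 (bridgehead benzoylation). The bridgehead carbanion sits next to the quaternary C8 and may not acylate cleanly with an acid chloride. The fallback sets out from 21: the lithio ketone 23 is trapped with benzaldehyde, a smaller and more reactive electrophile, to give the bridgehead carbinol F3, which is oxidised with Dess–Martin periodinane (CH2Cl2, rt). This comes back to the route at 24.

Further compounds
F1 | step 11 | trimethylsilyl enol ether of 17 (ring ketone silylated toward C1) | CC(C)=CCC/C(C)=C/C[C@]1(C(=O)C(CC=C(C)C)=C(SC)SC)C[C@@H](CC=C(C)C)C(C)(C)C=C1O[Si](C)(C)C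
F2 | step 14 | isopropenyl analogue of 21 (prop-1-en-2-yl in place of isopropyl at Cc) | CC(C)=CCC/C(C)=C/C[C@@]12C[C@H]3C[C@@H]4C(C)(C)[C@@H](C(C)=C)C[C@]4(C1=O)C(=O)[C@@H](C2=O)C3(C)C
F3 | step 15 | C1-[hydroxy(phenyl)methyl] derivative of 21 (bridgehead carbinol, carbinol centre not defined) | CC(C)=CCC/C(C)=C/C[C@@]12C[C@H]3C[C@@H]4C(C)(C)[C@@H](C(C)C)C[C@]4(C1=O)C(=O)[C@@](C(O)c1ccccc1)(C2=O)C3(C)C
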